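The route rests on closing ring C through the C2–C3 bond. In the target, C2 is a CH bonded to O1 and to C1' of the electron-rich ring B. Opened up, it is the OCH2 group of an aryl benzyl ether, doubly activated and placed for six-membered closure onto C3. The precursor is a ring A diazomethyl ketone flanked by this benzyl ether and by a silyl ether that offers no competing C–H, with methoxy and prenyl groups already in place. A chiral dirhodium carboxylate releases nitrogen and the C3 carbene inserts into one enantiotopic C2–H, creating ring C, the C2–C3 bond and the C2 stereocentre together. Substrate-controlled C3 hydroxylation and desilylation finish.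

Key step: step 9

Abbreviations: TBS = tert-butyldimethylsilyl; TMS = trimethylsilyl; prenyl = 3-methylbut-2-enyl; ArB = 3-(tert-butyldimethylsilyloxy)-4-methoxyphenyl (the later ring B). Flavanone numbering is used for rings A, B and C. In the acetophenones the acyl-bearing carbon is C1.

Assumption: the sense of induction of the chiral dirhodium catalyst on this substrate must be established in a test run. Whichever catalyst enantiomer, from L- or D-proline, delivers the 2S flavanone is then used.

Stereochemical remark: the spatial arrangement at C2 is the same in the flavanone and in the target. The descriptor changes from 2S to 2R only because the new C3 oxygen raises the rank of C3 above C1'.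

Design remarks:
- The tertiary ether is made first, on the symmetric diphenol, where one hydroxyl is always free of the hydrogen bond to the acetyl group. The easier benzylic etherification is left for the chelated hydroxyl.
- Both phenols are carried as silyl ethers, so O5 bears no C–H next to the carbene and one fluoride step ends the route.
- The C3 oxygen comes from an N-sulfonyloxaziridine and not from a peracid, because the prenyl alkene has to survive.

Step 1
Reactants: 1 2',6'-dihydroxy-4'-methoxyacetophenone; 2 2-methylbut-3-yn-2-ol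
Product: 4 1-[2-hydroxy-4-methoxy-6-(2-methylbut-3-yn-2-yloxy)phenyl]ethanone, via 2-methylbut-3-yn-2-yl trifluoroacetate 3 (not isolated)
Conditions: (CF3CO)2O, DBU, MeCN, 0 °C (2 to 3); then 1, DBU, CuCl2 (0.1 mol %), MeCN, 0 °C
Reagents that add atoms: trifluoroacetic anhydride O=C(OC(=O)C(F)(F)F)C(F)(F)F (its acyl group appears in 3 only)
Why: Copper-catalysed propargylic etherification of a phenol with a tertiary propargylic ester: copper activates 3 so that the phenoxide is taken up at the tertiary carbon without an SN2 event, and since the acetyl oxygen can chelate only one of the two equivalent hydroxyls of 1 at a time the first etherification is easy, whereas the firmly chelated hydroxyl left in 4 resists a second one.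

Step 2
Reactants: 4 1-[2-hydroxy-4-methoxy-6-(2-methylbut-3-yn-2-yloxy)phenyl]ethanone
Product: 5 1-[2-hydroxy-4-methoxy-6-(2-methylbut-3-en-2-yloxy)phenyl]ethanone
Conditions: H2 (1 atm), Pd/CaCO3 poisoned with Pb(OAc)2 (Lindlar catalyst), quinoline, EtOAc, rt
Reagents that add atoms: none
Why: Lindlar semihydrogenation, in which the poisoned palladium surface releases the terminal alkene before it is reduced further and leaves the aryl ketone and the tertiary C–O bond alone.

Step 3
Reactants: 6 isovanillin (3-hydroxy-4-methoxybenzaldehyde)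
Product: 7 3-(tert-butyldimethylsilyloxy)-4-methoxybenzaldehyde
Conditions: TBSCl, imidazole, CH2Cl2, rt
Reagents that add atoms: tert-butyldimethylsilyl chloride CC(C)(C)[Si](C)(C)Cl
Why: Imidazole-promoted O-silylation of a phenol, to which the aldehyde is inert.

Step 4
Reactants: 7 3-(tert-butyldimethylsilyloxy)-4-methoxybenzaldehyde
Product: 8 [3-(tert-butyldimethylsilyloxy)-4-methoxyphenyl]methanol
Conditions: NaBH4, MeOH/THF, 0 °C
Reagents that add atoms: none
Why: Borohydride reduction of an aromatic aldehyde to the benzylic alcohol, short and cold enough for the aryl silyl ether to survive.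

Step 5
Reactants: 5 1-[2-hydroxy-4-methoxy-6-(2-methylbut-3-en-2-yloxy)phenyl]ethanone; 8 [3-(tert-butyldimethylsilyloxy)-4-methoxyphenyl]methanol
Product: 9 1-[2-(ArB-methoxy)-4-methoxy-6-(2-methylbut-3-en-2-yloxy)phenyl]ethanone
Conditions: PPh3, DIAD, THF, 0 °C to rt
Reagents that add atoms: none
Why: Mitsunobu etherification, a neutral method known to work on phenols chelated to an ortho acyl group, joins the primary benzylic alcohol to the only free hydroxyl of 5, so the substitution pattern of ring A is fixed without ambiguity and neither the aryl silyl ether nor the acid- and heat-sensitive tertiary allyl ether is put under stress.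

Step 6
Reactants: 9 1-[2-(ArB-methoxy)-4-methoxy-6-(2-methylbut-3-en-2-yloxy)phenyl]ethanone
Product: 11 1-[2-(ArB-methoxy)-6-hydroxy-4-methoxy-5-prenylphenyl]ethanone, via ortho-dienone 10 (not isolated)
Conditions: PhNEt2, 130 °C, argon
Reagents that add atoms: none
Why: Aromatic Claisen rearrangement: of the two ortho carbons only C5 is free (C1 carries the acetyl group), the [3,3] shift turns the 1,1-dimethylallyl ether into a C-bound prenyl group, and enolisation of 10 to the chelated phenol should outrun a Cope shift to the para carbon, which would have to build a crowded quaternary centre; the basic solvent guards the tertiary ether against acid-induced ionisation.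

Step 7
Reactants: 11 1-[2-(ArB-methoxy)-6-hydroxy-4-methoxy-5-prenylphenyl]ethanone
Product: 12 1-[2-(ArB-methoxy)-6-(tert-butyldimethylsilyloxy)-4-methoxy-5-prenylphenyl]ethanone
Conditions: TBSOTf, 2,6-lutidine, CH2Cl2, 0 °C
Reagents that add atoms: tert-butyldimethylsilyl triflate CC(C)(C)[Si](C)(C)OS(=O)(=O)C(F)(F)F
Why: O-Silylation with a silyl triflate and a hindered pyridine base, reactive enough for a chelated phenol flanked on both sides; a silyl group is chosen because the atom bound to O is silicon and carries no hydrogen that the later carbene could attack.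

Step 8
Reactants: 12 1-[2-(ArB-methoxy)-6-(tert-butyldimethylsilyloxy)-4-methoxy-5-prenylphenyl]ethanone
Product: 14 2-diazo-1-[2-(ArB-methoxy)-6-(tert-butyldimethylsilyloxy)-4-methoxy-5-prenylphenyl]ethanone, via trifluoroacetyl diketone 13 (not isolated)
Conditions: LiN(SiMe3)2, THF, −78 °C; CF3CO2CH2CF3, −78 °C; 5% aq HCl wash; then MsN3, Et3N, H2O (1 equiv), MeCN, rt
Reagents that add atoms: methanesulfonyl azide CS(=O)(=O)N=[N+]=[N-]; 2,2,2-trifluoroethyl trifluoroacetate O=C(OCC(F)(F)F)C(F)(F)F (its acyl group appears in 13 only)
Why: Detrifluoroacetylative variant of the Regitz diazo transfer: the unhindered methyl group is enolised kinetically, C-trifluoroacetylation gives the activated 1,3-diketone 13, and the sulfonyl azide transfers N2 to its central carbon while the trifluoroacetyl group leaves on the sulfonamide nitrogen; the low temperature and the immediate acylation leave the ortho silyl group no time to migrate to the enolate oxygen.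

Step 9
Reactants: 14 2-diazo-1-[2-(ArB-methoxy)-6-(tert-butyldimethylsilyloxy)-4-methoxy-5-prenylphenyl]ethanone
Product: 16 (2S)-5,3'-bis(tert-butyldimethylsilyloxy)-7,4'-dimethoxy-6-prenylflavanone, via rhodium carbene 15 (not isolated)
Conditions: dirhodium tetrakis[N-(phenylsulfonyl)prolinate], Rh2(BSP)4 (1 mol %, of the appropriate handedness for 16), CH2Cl2, 4 Å MS, rt, syringe-pump addition of 14 at high dilution
Reagents that add atoms: none
Why: Nitrogen loss from 14 at the dirhodium core gives the electrophilic carbene 15, and its C3 takes up one C2–H bond through a concerted but asynchronous three-centre transition state in which the positive charge building at C2 is carried by O1 and by the para-methoxy group of ring B. The closest known reaction type is the chiral dirhodium carboxylate-catalysed C–H insertion of ortho-alkoxyaryl diazoketones to chroman-4-ones. Ring C closes by 1,6-insertion to a six-membered ring (C3, C4, C4a, C8a, O1, C2), the normally favoured five-membered mode being excluded because the atom at that distance is O1 and bears no hydrogen. C2 is the only new stereocentre and is under pure catalyst control: the prolinate ligand wall selects one of the two enantiotopic benzylic hydrogens and the insertion occurs with retention at that C–H bond. The selectivity needed is insertion over attack of O1 on the carbene with subsequent 1,2-benzyl migration, and it is secured by the low basicity of an aryl ether oxygen, by the strong activation of the C2–H bonds and by a rhodium carboxylate, which favours C–H insertion where copper catalysts favour ylides. Competing sites are designed out: O5 carries silicon so that no C–H lies at ring-forming distance on that side, the prenyl alkene sits meta to the acyl group and cannot reach C3, and slow addition at high dilution holds back bimolecular cyclopropanation and carbene dimerisation.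

Step 10
Reactants: 16 (2S)-5,3'-bis(tert-butyldimethylsilyloxy)-7,4'-dimethoxy-6-prenylflavanone
Product: 17 (2S)-2-ArB-5-(tert-butyldimethylsilyloxy)-7-methoxy-6-prenyl-4-(trimethylsilyloxy)-2H-chromene
Conditions: Et3N, then TMSOTf, CH2Cl2, −78 to 0 °C; cold aq NaHCO3 wash, used crude
Reagents that add atoms: trimethylsilyl triflate C[Si](C)(C)OS(=O)(=O)C(F)(F)F
Why: Soft enolisation: the silyl triflate activates the ketone oxygen and the amine, present from the start, removes H3 at once, so that no free enolate and no long-lived oxocarbenium ion is formed and the retro-oxa-Michael opening of ring C, which would erase C2, is avoided; the small trimethylsilyl group fits beside the peri 5-silyloxy group.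

Step 11
Reactants: 17 (2S)-2-ArB-5-(tert-butyldimethylsilyloxy)-7-methoxy-6-prenyl-4-(trimethylsilyloxy)-2H-chromene
Product: 19 (2R,3R)-5,3'-bis(tert-butyldimethylsilyloxy)-3-hydroxy-7,4'-dimethoxy-6-prenylflavanone, via silyloxy epoxide 18 (not isolated)
Conditions: 2-(phenylsulfonyl)-3-phenyloxaziridine (1.1 equiv), CH2Cl2, rt; then aq citric acid, THF, 0 °C
Reagents that add atoms: 2-(phenylsulfonyl)-3-phenyloxaziridine O=S(=O)(c1ccccc1)N1OC1c1ccccc1
Why: Rubottom-type oxidation with a neutral, aprotic N-sulfonyloxaziridine, which transfers oxygen to the electron-rich enol ether at room temperature but needs heating to epoxidise an unactivated trisubstituted alkene, so that the prenyl group is spared; oxygen arrives on the face of the C3–C4 double bond opposite to ring B on C2 (substrate control), giving 18, whose mild acidic opening retains the C3–O bond and gives the 2,3-trans (2R,3R) ketol, which is also the more stable diequatorial isomer.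

Step 12
Reactants: 19 (2R,3R)-5,3'-bis(tert-butyldimethylsilyloxy)-3-hydroxy-7,4'-dimethoxy-6-prenylflavanone
Product: 20 (2R,3R)-3,5,3'-trihydroxy-7,4'-dimethoxy-6-prenylflavanone (CNP0146895.1)
Conditions: Bu4NF, AcOH (1:1, 2.5 equiv each), THF, 0 °C, argon
Reagents that add atoms: none
Why: Fluoride cleavage of the two aryl silyl ethers, buffered with acetic acid so that no phenoxide or enolate accumulates and the base-sensitive trans ketol is protected from epimerisation, ring opening and aerial oxidation.

Compound list
1 | 2',6'-dihydroxy-4'-methoxyacetophenone | CC(=O)c1c(O)cc(OC)cc1O | starting material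
2 | 2-methylbut-3-yn-2-ol | CC(C)(O)C#C | starting material
3 | 2-methylbut-3-yn-2-yl trifluoroacetate | C#CC(C)(C)OC(=O)C(F)(F)F | intermediate
4 | 1-[2-hydroxy-4-methoxy-6-(2-methylbut-3-yn-2-yloxy)phenyl]ethanone | CC(=O)c1c(O)cc(OC)cc1OC(C)(C)C#C | intermediate
5 | 1-[2-hydroxy-4-methoxy-6-(2-methylbut-3-en-2-yloxy)phenyl]ethanone | CC(=O)c1c(O)cc(OC)cc1OC(C)(C)C=C | intermediate
6 | isovanillin (3-hydroxy-4-methoxybenzaldehyde) | COc1ccc(C=O)cc1O | starting material
7 | 3-(tert-butyldimethylsilyloxy)-4-methoxybenzaldehyde | COc1ccc(C=O)cc1O[Si](C)(C)C(C)(C)C | intermediate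
8 | [3-(tert-butyldimethylsilyloxy)-4-methoxyphenyl]methanol | COc1ccc(CO)cc1O[Si](C)(C)C(C)(C)C | intermediate
9 | 1-[2-(ArB-methoxy)-4-methoxy-6-(2-methylbut-3-en-2-yloxy)phenyl]ethanone | COc1ccc(COc2cc(OC)cc(OC(C)(C)C=C)c2C(C)=O)cc1O[Si](C)(C)C(C)(C)C | intermediate
10 | 2-acetyl-3-(ArB-methoxy)-5-methoxy-6-prenylcyclohexa-2,4-dien-1-one (racemic at C6, transient) | CC(=O)C1=C(OCc2ccc(OC)c(O[Si](C)(C)C(C)(C)C)c2)C=C(OC)C(CC=C(C)C)C1=O | intermediate
11 | 1-[2-(ArB-methoxy)-6-hydroxy-4-methoxy-5-prenylphenyl]ethanone | COc1ccc(COc2cc(OC)c(CC=C(C)C)c(O)c2C(C)=O)cc1O[Si](C)(C)C(C)(C)C | intermediate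
12 | 1-[2-(ArB-methoxy)-6-(tert-butyldimethylsilyloxy)-4-methoxy-5-prenylphenyl]ethanone | COc1ccc(COc2cc(OC)c(CC=C(C)C)c(O[Si](C)(C)C(C)(C)C)c2C(C)=O)cc1O[Si](C)(C)C(C)(C)C | intermediate
13 | 4,4,4-trifluoro-1-[2-(ArB-methoxy)-6-(tert-butyldimethylsilyloxy)-4-methoxy-5-prenylphenyl]butane-1,3-dione | COc1ccc(COc2cc(OC)c(CC=C(C)C)c(O[Si](C)(C)C(C)(C)C)c2C(=O)CC(=O)C(F)(F)F)cc1O[Si](C)(C)C(C)(C)C | intermediate
14 | 2-diazo-1-[2-(ArB-methoxy)-6-(tert-butyldimethylsilyloxy)-4-methoxy-5-prenylphenyl]ethanone (key-step precursor) | COc1ccc(COc2cc(OC)c(CC=C(C)C)c(O[Si](C)(C)C(C)(C)C)c2C(=O)C=[N+]=[N-])cc1O[Si](C)(C)C(C)(C)C | intermediate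
15 | rhodium carbene from 14 (C3 bound to the Rh2(BSP)4 core, which is abbreviated to one Rh atom in the SMILES) | COc1ccc(COc2cc(OC)c(CC=C(C)C)c(O[Si](C)(C)C(C)(C)C)c2C(=O)C=[Rh])cc1O[Si](C)(C)C(C)(C)C | intermediate
16 | (2S)-5,3'-bis(tert-butyldimethylsilyloxy)-7,4'-dimethoxy-6-prenylflavanone (key-step product) | COc1ccc([C@H]2Oc3cc(OC)c(CC=C(C)C)c(O[Si](C)(C)C(C)(C)C)c3C(=O)C2)cc1O[Si](C)(C)C(C)(C)C | intermediate
17 | (2S)-2-ArB-5-(tert-butyldimethylsilyloxy)-7-methoxy-6-prenyl-4-(trimethylsilyloxy)-2H-chromene | COc1ccc([C@H]2Oc3cc(OC)c(CC=C(C)C)c(O[Si](C)(C)C(C)(C)C)c3C(O[Si](C)(C)C)=C2)cc1O[Si](C)(C)C(C)(C)C | intermediate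
18 | (2R,3R,4R)-3,4-epoxy-4-(trimethylsilyloxy)-5,3'-bis(tert-butyldimethylsilyloxy)-7,4'-dimethoxy-6-prenylflavan (epoxide oxygen on the face of ring C opposite to ring B) | COc1ccc([C@H]2Oc3cc(OC)c(CC=C(C)C)c(O[Si](C)(C)C(C)(C)C)c3[C@]4(O[Si](C)(C)C)O[C@H]24)cc1O[Si](C)(C)C(C)(C)C | intermediate
19 | (2R,3R)-5,3'-bis(tert-butyldimethylsilyloxy)-3-hydroxy-7,4'-dimethoxy-6-prenylflavanone (2,3-trans) | COc1ccc([C@H]2Oc3cc(OC)c(CC=C(C)C)c(O[Si](C)(C)C(C)(C)C)c3C(=O)[C@@H]2O)cc1O[Si](C)(C)C(C)(C)C | intermediate
20 | (2R,3R)-3,5,3'-trihydroxy-7,4'-dimethoxy-6-prenylflavanone (2,3-trans, CNP0146895.1) | COc1ccc([C@H]2Oc3cc(OC)c(CC=C(C)C)c(O)c3C(=O)[C@@H]2O)cc1O | target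

Total step count: 12. Longest linear sequence: 10 steps (steps 1, 2 and 5 to 12 from 1; the branch from 6, steps 3, 4 and 5 to 12, is equally long).

Steps most likely to fail

First, step 9. Three processes may spoil it:
- capture of the carbene by the lone pair of O1 followed by benzyl migration;
- hydride transfer with fragmentation of the very electron-rich benzyl ether;
- weak discrimination between the two benzylic hydrogens.

The fallback gives up the carbene. It builds the pyranone first and forms the C2–C1' bond last by asymmetric conjugate arylation. It sets out from 12. Oxidative removal of the electron-rich benzyl group (DDQ, CH2Cl2/pH 7 buffer, 0 °C) would return aldehyde 7 and give 1-[2-(tert-butyldimethylsilyloxy)-6-hydroxy-4-methoxy-3-prenylphenyl]ethanone F1. Condensation with N,N-dimethylformamide dimethyl acetal (toluene, 90 °C) would give (E)-3-(dimethylamino)-1-[2-(tert-butyldimethylsilyloxy)-6-hydroxy-4-methoxy-3-prenylphenyl]prop-2-en-1-one F2. Brief treatment with aqueous HCl in CH2Cl2 would close this, with loss of dimethylamine, to 5-(tert-butyldimethylsilyloxy)-7-methoxy-6-prenylchromone F3. A Hayashi–Miyaura 1,4-addition of purchased [3-(tert-butyldimethylsilyloxy)-4-methoxyphenyl]boronic acid F4 would follow, with [Rh(OH)(cod)]2 and an electron-poor chiral bisphosphine of the MeO-BIPHEP family in toluene at rt. This comes back to the route at 16.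

Second, step 11. Oxygen transfer to the crowded enol ether may be slow, so that forcing conditions erode the preference over the prenyl alkene, or the facial selectivity may be imperfect. The fallback replaces oxygen-atom transfer by a polar C–O bond formation with an electrophile that cannot epoxidise. It sets out from 17. An O-selective nitroso aldol reaction with nitrosobenzene (Et3SiOTf cat., CH2Cl2, −78 °C), again anti to ring B, would give (2R,3R)-5,3'-bis(tert-butyldimethylsilyloxy)-7,4'-dimethoxy-3-(phenylaminooxy)-6-prenylflavanone F5. Reductive cleavage of its N–O bond (Zn dust, AcOH/THF, 0 °C) would release aniline and come back to the route at 19.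

Third, step 8. The ortho silyl group may migrate to the enolate oxygen, or it may be lost in the aqueous amine medium of the transfer stage. The fallback avoids any metal enolate. It sets out from 12. Heating with N,N-dimethylformamide dimethyl acetal (neat, 100 °C) would give (E)-3-(dimethylamino)-1-[2-(ArB-methoxy)-6-(tert-butyldimethylsilyloxy)-4-methoxy-5-prenylphenyl]prop-2-en-1-one F6. Tosyl azide in MeCN at rt would add to the enamine double bond, and cycloreversion of the adduct would expel the sulfonyl formamidine. This comes back to the route at 14.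

Further compounds
F1 | step 9 | 1-[2-(tert-butyldimethylsilyloxy)-6-hydroxy-4-methoxy-3-prenylphenyl]ethanone | CC(=O)c1c(O)cc(OC)c(CC=C(C)C)c1O[Si](C)(C)C(C)(C)C
F2 | step 9 | (E)-3-(dimethylamino)-1-[2-(tert-butyldimethylsilyloxy)-6-hydroxy-4-methoxy-3-prenylphenyl]prop-2-en-1-one | CN(C)/C=C/C(=O)c1c(O)cc(OC)c(CC=C(C)C)c1O[Si](C)(C)C(C)(C)C
F3 | step 9 | 5-(tert-butyldimethylsilyloxy)-7-methoxy-6-prenylchromone | COc1cc2occc(=O)c2c(O[Si](C)(C)C(C)(C)C)c1CC=C(C)C
F4 | step 9 | [3-(tert-butyldimethylsilyloxy)-4-methoxyphenyl]boronic acid | COc1ccc(B(O)O)cc1O[Si](C)(C)C(C)(C)C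
F5 | step 11 | (2R,3R)-5,3'-bis(tert-butyldimethylsilyloxy)-7,4'-dimethoxy-3-(phenylaminooxy)-6-prenylflavanone | COc1ccc([C@H]2Oc3cc(OC)c(CC=C(C)C)c(O[Si](C)(C)C(C)(C)C)c3C(=O)[C@@H]2ONc4ccccc4)cc1O[Si](C)(C)C(C)(C)C
F6 | step 8 | (E)-3-(dimethylamino)-1-[2-(ArB-methoxy)-6-(tert-butyldimethylsilyloxy)-4-methoxy-5-prenylphenyl]prop-2-en-1-one | CN(C)/C=C/C(=O)c1c(OCc2ccc(OC)c(O[Si](C)(C)C(C)(C)C)c2)cc(OC)c(CC=C(C)C)c1O[Si](C)(C)C(C)(C)C
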